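**Retrosynthetic overview**
1. The target acid comes from saponification, preceded by cross-metathesis (CH=CH2 to CH=CMe2) on a bicyclic ester whose C4 chain ends in an acid-inert vinyl group.
2. One enantioselective proton-initiated bicyclization of an acyclic all-E pentaenoate makes rings A and B, the C8=C9 alkene and all three stereocentres (C4, C5, C10). It starts at the C14=C15 alkene, as in the presumed cyclization of geranylfarnesyl diphosphate at its penultimate alkene.
3. Ring order: ring A forms first (C4–C5 bond), then ring B (C9–C10 bond), and loss of H-9 ends the cascade.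
4. The pentaenoate comes from an allyl–allyl coupling, after E-selective oxidation of the terminal methyl group of ethyl geranylgeranoate, which comes from a Horner–Wadsworth–Emmons reaction of farnesylacetone.

Atom labels: acyclic esters are numbered from the ester carbon (C1). Bicyclic compounds carry labdane labels: C4 is the quaternary carbon with CH3 and the chain, C5 the ring-fusion CH, C10 the ring-fusion C–CH3, and C8=C9 the ring alkene. Plain numbers are compounds.

Assumption: (5E,9E)-farnesylacetone is bought geometrically pure, and the (R)-ligand of step 5 gives the 5S,10S series as it does with homofarnesyl substrates; if the sense is reversed, the equally available (S)-ligand is used.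

**Step 1**
Reactants: 1 (5E,9E)-6,10,14-trimethylpentadeca-5,9,13-trien-2-one (farnesylacetone); 2 triethyl phosphonoacetate
Product: 4 ethyl (2E,6E,10E)-3,7,11,15-tetramethylhexadeca-2,6,10,14-tetraenoate (ethyl geranylgeranoate), via sodium phosphonoacetate carbanion 3 (not isolated)
Conditions: NaH, THF, 0 °C, then 1, rt → 50 °C; SiO2 separation of 2E from 2Z (about 4:1)
Reagents that add atoms: triethyl phosphonoacetate (2), CCOC(=O)CP(=O)(OCC)OCC
Why: Horner–Wadsworth–Emmons olefination of a methyl ketone favours the 2E β-methyl enoate, and the minor 2Z isomer is removed by chromatography.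

**Step 2**
Reactants: 4 ethyl geranylgeranoate
Product: 5 ethyl (2E,6E,10E,14E)-16-hydroxy-3,7,11,15-tetramethylhexadeca-2,6,10,14-tetraenoate
Conditions: SeO2 (0.1 equiv), t-BuOOH (2.5 equiv), salicylic acid (0.1 equiv), CH2Cl2, 0 °C → rt, stopped at about 50 % conversion, 4 recycled
Reagents that add atoms: selenium dioxide, O=[Se]=O; tert-butyl hydroperoxide, CC(C)(C)OO
Why: Catalytic Riley allylic oxidation (ene reaction, then [2,3]-shift) picks the least hindered, most electron-rich terminal isopropylidene and hydroxylates only its E-methyl group, which fixes the 14E geometry that later becomes the C4 configuration.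

**Step 3**
Reactants: 5 the 16-hydroxy ester
Product: 6 ethyl (2E,6E,10E,14E)-16-bromo-3,7,11,15-tetramethylhexadeca-2,6,10,14-tetraenoate
Conditions: CBr4, PPh3, CH2Cl2, −20 → 0 °C
Reagents that add atoms: tetrabromomethane, BrC(Br)(Br)Br
Why: Appel bromination is a neutral SN2 displacement at the primary allylic carbon, so no allylic shift or E/Z loss occurs.

**Step 4**
Reactants: 6 the 16-bromo ester; 7 allyltributylstannane
Product: 8 ethyl (2E,6E,10E,14E)-3,7,11,15-tetramethylnonadeca-2,6,10,14,18-pentaenoate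
Conditions: Pd2(dba)3 (2.5 mol %), P(2-furyl)3 (10 mol %), LiCl, THF, 45 °C
Reagents that add atoms: allyltributylstannane (7), C=CC[Sn](CCCC)(CCCC)CCCC
Why: In this Stille-type allyl–allyl coupling the syn π-allylpalladium intermediate bonds at its unhindered CH2 terminus, which keeps 14E and leaves the ester untouched.

**Step 5**
Reactants: 8 the all-E pentaenoate
Product: 10 ethyl (2E)-5-[(4aS,5S,8aS)-5-(but-3-en-1-yl)-2,5,8a-trimethyl-3,4,4a,5,6,7,8,8a-octahydronaphthalen-1-yl]-3-methylpent-2-enoate, via exocyclic-alkene isomer 9 (not isolated)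
Conditions: SnCl4 (3.2 equiv), (R)-2-(2-fluorobenzyloxy)-2'-hydroxy-1,1'-binaphthyl (2.2 equiv), toluene, −78 °C, 72 h; then CF3CO2H (5 equiv), CH2Cl2, −78 → −40 °C; aq. NaHCO3
Reagents that add atoms: none
Why: Proposed new method: an enantioselective proton-initiated polyene bicyclization (closest known types: cyclizations with BINOL-ether·SnCl4 Lewis-acid-assisted Brønsted acids, and the SnCl4 bicyclization of geranylgeranoates to labdadienoates) is extended to an initiating alkene that carries a chain; the vinyl end and the SnCl4-bound enoate are too electron-poor to be protonated, and the bound ester also weakens C6=C7 as a participating neighbour, so C14=C15 is the only trisubstituted alkene with a fully nucleophilic partner; the chiral acid protonates it at C14 on one face while C10 adds anti at C15 through a chair–chair fold, so the 14E geometry puts the butenyl chain equatorial (4S), the 10E geometry gives the trans fusion (5S,10S), and CF3CO2H·SnCl4 then closes any monocyclic material and moves the kinetic alkene of 9 to the most substituted C8=C9 position.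

**Step 6**
Reactants: 10 the bicyclic vinyl ester; 11 2-methyl-2-butene
Product: 12 ethyl (2E)-3-methyl-5-[(4aS,5S,8aS)-2,5,8a-trimethyl-5-(4-methylpent-3-en-1-yl)-3,4,4a,5,6,7,8,8a-octahydronaphthalen-1-yl]pent-2-enoate
Conditions: second-generation Grubbs catalyst RuCl2(=CHPh)(PCy3)(H2IMes) (3 mol %), 2-methyl-2-butene/CH2Cl2 1:1, sealed tube, 40 °C
Reagents that add atoms: 2-methyl-2-butene (11), CC=C(C)C
Why: In this cross-metathesis only the monosubstituted vinyl group reacts, the tetrasubstituted ring alkene and the β,β-disubstituted enoate are spectators, and no stereocentre is touched.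

**Step 7**
Reactants: 12 the ethyl ester
Product: 14 (2E)-3-methyl-5-[(4aS,5S,8aS)-2,5,8a-trimethyl-5-(4-methylpent-3-en-1-yl)-3,4,4a,5,6,7,8,8a-octahydronaphthalen-1-yl]pent-2-enoic acid (CNP0237483.2), via lithium carboxylate 13 (not isolated)
Conditions: LiOH·H2O (10 equiv), THF/MeOH/H2O, 55 °C; then 1 M HCl to pH 3, 0 °C
Reagents that add atoms: lithium hydroxide, [Li+].[OH-]
Why: Saponification by acyl-oxygen cleavage leaves the 2E alkene and the stereocentres alone, and the cold, brief acidification spares the two electron-rich alkenes.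

**Compound list**
1 | (5E,9E)-6,10,14-trimethylpentadeca-5,9,13-trien-2-one | CC(=O)CC/C=C(\C)CC/C=C(\C)CCC=C(C)C | starting material
2 | triethyl phosphonoacetate | CCOC(=O)CP(=O)(OCC)OCC | starting material
3 | sodium salt of the triethyl phosphonoacetate carbanion | CCOC(=O)[CH-]P(=O)(OCC)OCC.[Na+] | intermediate (not isolated)
4 | ethyl (2E,6E,10E)-3,7,11,15-tetramethylhexadeca-2,6,10,14-tetraenoate | CCOC(=O)/C=C(\C)CC/C=C(\C)CC/C=C(\C)CCC=C(C)C | intermediate
5 | ethyl (2E,6E,10E,14E)-16-hydroxy-3,7,11,15-tetramethylhexadeca-2,6,10,14-tetraenoate | CCOC(=O)/C=C(\C)CC/C=C(\C)CC/C=C(\C)CC/C=C(\C)CO | intermediate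
6 | ethyl (2E,6E,10E,14E)-16-bromo-3,7,11,15-tetramethylhexadeca-2,6,10,14-tetraenoate | CCOC(=O)/C=C(\C)CC/C=C(\C)CC/C=C(\C)CC/C=C(\C)CBr | intermediate
7 | allyltributylstannane | C=CC[Sn](CCCC)(CCCC)CCCC | starting material
8 | ethyl (2E,6E,10E,14E)-3,7,11,15-tetramethylnonadeca-2,6,10,14,18-pentaenoate | CCOC(=O)/C=C(\C)CC/C=C(\C)CC/C=C(\C)CC/C=C(\C)CCC=C | intermediate
9 | ethyl (2E)-5-[(1S,4aS,5S,8aR)-5-(but-3-en-1-yl)-5,8a-dimethyl-2-methylidenedecahydronaphthalen-1-yl]-3-methylpent-2-enoate | C=CCC[C@]1(C)CCC[C@]2(C)[C@@H](CC/C(C)=C/C(=O)OCC)C(=C)CC[C@@H]12 | intermediate (not isolated)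
10 | ethyl (2E)-5-[(4aS,5S,8aS)-5-(but-3-en-1-yl)-2,5,8a-trimethyl-3,4,4a,5,6,7,8,8a-octahydronaphthalen-1-yl]-3-methylpent-2-enoate | C=CCC[C@]1(C)CCC[C@]2(C)C(CC/C(C)=C/C(=O)OCC)=C(C)CC[C@@H]12 | intermediate
11 | 2-methyl-2-butene | CC=C(C)C | starting material
12 | ethyl (2E)-3-methyl-5-[(4aS,5S,8aS)-2,5,8a-trimethyl-5-(4-methylpent-3-en-1-yl)-3,4,4a,5,6,7,8,8a-octahydronaphthalen-1-yl]pent-2-enoate | CC(C)=CCC[C@]1(C)CCC[C@]2(C)C(CC/C(C)=C/C(=O)OCC)=C(C)CC[C@@H]12 | intermediate
13 | lithium salt of 14 | CC(C)=CCC[C@]1(C)CCC[C@]2(C)C(CC/C(C)=C/C(=O)[O-])=C(C)CC[C@@H]12.[Li+] | intermediate (not isolated)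
14 | (2E)-3-methyl-5-[(4aS,5S,8aS)-2,5,8a-trimethyl-5-(4-methylpent-3-en-1-yl)-3,4,4a,5,6,7,8,8a-octahydronaphthalen-1-yl]pent-2-enoic acid | CC(C)=CCC[C@]1(C)CCC[C@]2(C)C(CC/C(C)=C/C(=O)O)=C(C)CC[C@@H]12 | target

**Total step count:** 7. **Longest linear sequence:** 7.

**Steps most likely to fail**

Step 5 is the weakest point, for three reasons:
- (a) Protonation could also start at C10=C11.
- (b) A stepwise protonation would leak the 14E geometry into a C4 epimer and lower the ee.
- (c) The acid stage could stop at the C7 or exocyclic alkene isomers, or close a third ring onto the enoate.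

The fallback keeps the cationic bicyclization but shortens the polyene by one isoprene unit. The conjugated ester itself is then the terminator, and the initiating alkene is the only one with a nucleophilic neighbour. It sets out from 2 and 7 and comes back at 10. Commercial (5E)-geranylacetone F1 is olefinated with 2 (NaH, THF) to ethyl (2E,6E)-farnesoate F2. SeO2/t-BuOOH gives the 12-hydroxy ester F3, CBr4/PPh3 the 12-bromo ester F4, and 7 under Pd2(dba)3/P(2-furyl)3 the butenyl tetraenoate F5. The same chiral acid closes ring A. CF3CO2H·SnCl4 at −40 → 0 °C then closes ring B onto the α-carbon of the enoate and lets the alkene settle into conjugation, giving the bicyclic conjugated ester F6. i-Bu2AlH gives the allylic alcohol F7, CBr4/PPh3 the allylic bromide F8, and sodium ethyl acetoacetate the keto ester F9. KOH in aqueous ethanol at reflux (hydrolysis and decarboxylation) gives the methyl ketone F10, which with 2 and NaH gives 10.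

Step 2 may give low conversion, oxidation at internal alkenes, or over-oxidation to the enal. The fallback builds the 14E alkene by a sigmatropic rearrangement instead of a C–H oxidation, and it also bypasses steps 3 and 4. It sets out from 4 and comes back at 8. N-Bromosuccinimide in aqueous 1,2-dimethoxyethane attacks the exposed terminal alkene to give the bromohydrin F11. K2CO3 in methanol closes it to the terminal epoxide F12, and H5IO6 cleaves this to the C14 aldehyde F13. Isopropenylmagnesium bromide at −78 °C adds to the aldehyde only and gives the secondary allylic alcohol F14. Ethyl vinyl ether with Hg(OAc)2 gives the allyl vinyl ether F15, whose chair Claisen rearrangement at 110 °C gives the 14E aldehyde F16. Ph3P=CH2 turns F16 into 8.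

Step 4 may lose regiochemical or E/Z purity through the π-allylpalladium intermediate, and any 14Z material becomes the C4 epimer in step 5. The fallback replaces the metal-catalysed allyl–allyl coupling by a plain SN2 alkylation followed by semi-hydrogenation. It sets out from 6 and comes back at 8. 3-(Trimethylsilyl)propargyllithium (from 1-(trimethylsilyl)propyne and n-BuLi, THF, −78 °C) displaces the bromide to give the silyl enyne F17. K2CO3 in methanol gives the terminal alkyne F18. H2 over Pd/CaCO3 poisoned with Pb(OAc)2 and quinoline stops at the vinyl group of 8.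

**Further compounds**
F1 | step 5 | (5E)-6,10-dimethylundeca-5,9-dien-2-one (geranylacetone) | CC(=O)CC/C=C(\C)CCC=C(C)C
F2 | step 5 | ethyl (2E,6E)-3,7,11-trimethyldodeca-2,6,10-trienoate | CCOC(=O)/C=C(\C)CC/C=C(\C)CCC=C(C)C
F3 | step 5 | ethyl (2E,6E,10E)-12-hydroxy-3,7,11-trimethyldodeca-2,6,10-trienoate | CCOC(=O)/C=C(\C)CC/C=C(\C)CC/C=C(\C)CO
F4 | step 5 | ethyl (2E,6E,10E)-12-bromo-3,7,11-trimethyldodeca-2,6,10-trienoate | CCOC(=O)/C=C(\C)CC/C=C(\C)CC/C=C(\C)CBr
F5 | step 5 | ethyl (2E,6E,10E)-3,7,11-trimethylpentadeca-2,6,10,14-tetraenoate | CCOC(=O)/C=C(\C)CC/C=C(\C)CC/C=C(\C)CCC=C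
F6 | step 5 | ethyl (4aS,5S,8aS)-5-(but-3-en-1-yl)-2,5,8a-trimethyl-3,4,4a,5,6,7,8,8a-octahydronaphthalene-1-carboxylate | C=CCC[C@]1(C)CCC[C@]2(C)C(C(=O)OCC)=C(C)CC[C@@H]12
F7 | step 5 | [(4aS,5S,8aS)-5-(but-3-en-1-yl)-2,5,8a-trimethyl-3,4,4a,5,6,7,8,8a-octahydronaphthalen-1-yl]methanol | C=CCC[C@]1(C)CCC[C@]2(C)C(CO)=C(C)CC[C@@H]12
F8 | step 5 | (4aS,5S,8aS)-1-(bromomethyl)-5-(but-3-en-1-yl)-2,5,8a-trimethyl-3,4,4a,5,6,7,8,8a-octahydronaphthalene | C=CCC[C@]1(C)CCC[C@]2(C)C(CBr)=C(C)CC[C@@H]12
F9 | step 5 | ethyl 2-acetyl-3-[(4aS,5S,8aS)-5-(but-3-en-1-yl)-2,5,8a-trimethyl-3,4,4a,5,6,7,8,8a-octahydronaphthalen-1-yl]propanoate (both epimers at C2) | C=CCC[C@]1(C)CCC[C@]2(C)C(CC(C(C)=O)C(=O)OCC)=C(C)CC[C@@H]12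
F10 | step 5 | 4-[(4aS,5S,8aS)-5-(but-3-en-1-yl)-2,5,8a-trimethyl-3,4,4a,5,6,7,8,8a-octahydronaphthalen-1-yl]butan-2-one | C=CCC[C@]1(C)CCC[C@]2(C)C(CCC(C)=O)=C(C)CC[C@@H]12
F11 | step 2 | ethyl (2E,6E,10E)-14-bromo-15-hydroxy-3,7,11,15-tetramethylhexadeca-2,6,10-trienoate (racemic) | CCOC(=O)/C=C(\C)CC/C=C(\C)CC/C=C(\C)CCC(Br)C(C)(C)O
F12 | step 2 | ethyl (2E,6E,10E)-13-(3,3-dimethyloxiran-2-yl)-3,7,11-trimethyltrideca-2,6,10-trienoate (racemic) | CCOC(=O)/C=C(\C)CC/C=C(\C)CC/C=C(\C)CCC1OC1(C)C
F13 | step 2 | ethyl (2E,6E,10E)-3,7,11-trimethyl-14-oxotetradeca-2,6,10-trienoate | CCOC(=O)/C=C(\C)CC/C=C(\C)CC/C=C(\C)CCC=O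
F14 | step 2 | ethyl (2E,6E,10E)-14-hydroxy-3,7,11,15-tetramethylhexadeca-2,6,10,15-tetraenoate (racemic) | CCOC(=O)/C=C(\C)CC/C=C(\C)CC/C=C(\C)CCC(O)C(C)=C
F15 | step 2 | ethyl (2E,6E,10E)-14-(ethenyloxy)-3,7,11,15-tetramethylhexadeca-2,6,10,15-tetraenoate (racemic) | CCOC(=O)/C=C(\C)CC/C=C(\C)CC/C=C(\C)CCC(OC=C)C(C)=C
F16 | step 2 | ethyl (2E,6E,10E,14E)-3,7,11,15-tetramethyl-18-oxooctadeca-2,6,10,14-tetraenoate | CCOC(=O)/C=C(\C)CC/C=C(\C)CC/C=C(\C)CC/C=C(\C)CCC=O
F17 | step 4 | ethyl (2E,6E,10E,14E)-3,7,11,15-tetramethyl-19-(trimethylsilyl)nonadeca-2,6,10,14-tetraen-18-ynoate | CCOC(=O)/C=C(\C)CC/C=C(\C)CC/C=C(\C)CC/C=C(\C)CCC#C[Si](C)(C)C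
F18 | step 4 | ethyl (2E,6E,10E,14E)-3,7,11,15-tetramethylnonadeca-2,6,10,14-tetraen-18-ynoate | CCOC(=O)/C=C(\C)CC/C=C(\C)CC/C=C(\C)CC/C=C(\C)CCC#C
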